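**Early pitfall.** The blue run invites a reading of its first hour as the whole flask. It starts with none of the gas in solution, its readings end at 60.0 min, and portions come every 1.0 h, so it shows one portion.

the same everywhere: gas 27 mM (held)
- blue: starting material 51 mM (in portions, 4); second nucleophile 1.5 equiv; run made earlier; portions every 1.0 h
- birch: starting material 12 mM (in portions, 4); second nucleophile 1.00 equiv; the portions of starting material follow each other after 0.60 h, the first at the start; time 5.0 h
- larch: starting material 30 mM (in portions, 4); second nucleophile 1.00 equiv; the portions of starting material follow each other after 1.0 h, the first at the start; time 5.0 h
- alder: starting material 25 mM (in portions, 4); second nucleophile 3.00 equiv; the portions of starting material follow each other after 0.30 h, the first at the start; time 5.0 h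
- oak: starting material 46 mM (in portions, 4); second nucleophile 1.50 equiv; the portions of starting material follow each other after 3.0 h, the first at the start; time 5.0 h
- cedar: starting material 12 mM (in portions, 4); second nucleophile 0.750 equiv; the portions of starting material follow each other after 0.60 h, the first at the start; time 5.0 h
- maple: starting material 46 mM (in portions, 4); second nucleophile 1.50 equiv; the portions of starting material follow each other after 1.0 h, the first at the start; time 5.0 h

- blue (time / min: target / %, other capture product / %): 5.00: 0, 9.6; 15.0: 0, 18.5; 30.0: 0.8, 22.9; 40.0: 0.3, 24.3; 60.0: 0.4, 24.7

(readings scatter by 0.5 percentage points)

- at the start none of the gas is in solution
- percentages count the whole charge, also what has not yet gone in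

1. ranking by share of target in all that became target or other capture product, from high to low, at 5.0 h (birch / larch / alder / oak / cedar / maple)
2. the share of target in all that became target or other capture product of the flask you put first, at 5.0 h
3. the share of target in all that became target or other capture product of the flask you put last, at 5.0 h

**First instants.** The first portion is a quarter of the charge. In blue, other capture product reads 18.5% at 15.0 min and 24.7% at 60.0 min, which gives that portion a half-life near 7.52 min, as a reading. This decay looks like the rate-limiting step, with capture following quickly. Target reads 0.4%, less than the scatter of 0.5 percentage points, so nearly all of what is read at that time is other capture product.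

**Middle hours.** My own reading is that one short-lived intermediate is contested: dissolved gas makes target, and second nucleophile makes other capture product. Later portions then meet more dissolved gas, which starts from nothing and is fed towards 27 mM, and less second nucleophile, which capture and any side loss consume.

**End reckoning.** Whatever has gone in ends as one of the two products, so the share of target follows this contest. I therefore carry the crowding ratio, the starting second nucleophile as a fraction of the gas saturation level: 0.333 for cedar, 0.444 for birch, 1.11 for larch, 2.56 for oak and maple alike, and 2.78 for alder. With the charge of starting material and the portion timing held, a higher ratio should mean a lower share of target. I commit to cedar first and alder last, and hold the middle places loosely, since the charge and the portion timing differ there.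

**The forecast.** It gives alder > oak > maple > larch > birch > cedar, with 1.6% for the first flask and 0.2% for the last. Its ground is that “only absolute nucleophile concentration matters, not equivalents”. My reckoning uses the same concentrations but runs the opposite way, and the two part on that direction.

**Flask result.** The ranking is cedar > larch > birch > maple > oak > alder, from cedar at 38.2% to alder at 4.79%.

    starting material → intermediate (k = 0.00150 s⁻¹)
    first nucleophile + intermediate → target (k = 1.70 M⁻¹ s⁻¹)
    second nucleophile + intermediate → other capture product (k = 6.20 M⁻¹ s⁻¹)
    2 second nucleophile → homo dimer (k = 0.00220 M⁻¹ s⁻¹)
    gas ⇌ first nucleophile, rate k5*(csat - [first nucleophile]) (kL = 1.00 × 10⁻⁴ s⁻¹)

**Ratio reused.** The dissolved gas is the first nucleophile here. Cedar, with the smallest ratio, stands first, and alder, with the largest, stands last. Left ten times as long, cedar still shows 38.2%. A neighbour of cedar with 3.00 equiv of second nucleophile has a ratio of 1.33, higher than cedar's and lower than alder's, and its share falls between theirs, at 11.9%.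

The runs come from a simulation with constants of no real substance.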